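**Retrosynthetic overview**
1. Target 10 ⇒ enone 8: open the pyranone at O1–C2 (6-endo oxa-Michael closure). C3 is set when the resulting enol is protonated. This ring is formed last.
2. Enone 8 ⇒ alkyne 6 + salicylaldehyde 7: acyl–vinyl bond by branched Rh-catalysed alkyne hydroacylation.
3. Alkyne 6 ⇒ aldehyde 5: one-carbon homologation.
4. Chromene 5 ⇒ propargyl ether 3 ⇒ 1 + 2: regioselective O-alkylation, then aryl propargyl Claisen/electrocyclisation. The dimethylpyran ring is formed first.
5. Both benzene rings are bought; no protecting groups; the only stereocentre is created in the final step.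

Assumption: 7, 2 and the Ohira–Bestmann reagent are taken as catalogue chemicals. The sense of induction in step 5 cannot be predicted with certainty; the route is written with the TRIP enantiomer that gives the 3S product, to be chosen by a pilot run.

**Step 1**
Reactants: 1 3,4-dihydroxybenzaldehyde; 2 3-chloro-3-methylbut-1-yne (1.3 equiv)
Product: 3 3-hydroxy-4-[(2-methylbut-3-yn-2-yl)oxy]benzaldehyde
Conditions: K2CO3 (1.05 equiv), KI (10 mol %), CuI (2 mol %), DMF, 55 °C
Reagents that add atoms: none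
Why: The 4-OH (para to CHO) is about four pKa units more acidic than the 3-OH, so one equivalent of carbonate gives only the 4-phenoxide, which is alkylated by the copper-activated tertiary propargylic chloride (Cu-assisted Williamson-type O-propargylation).

**Step 2**
Reactants: 3 3-hydroxy-4-[(2-methylbut-3-yn-2-yl)oxy]benzaldehyde
Product: 5 8-hydroxy-2,2-dimethyl-2H-chromene-6-carbaldehyde, via allenyl catechol 4 (not isolated)
Conditions: PhNEt2, 200 °C
Reagents that add atoms: none
Why: Aromatic propargyl Claisen rearrangement to the only free ortho carbon gives allene 4, which closes by 1,5-H shift and 6π oxa-electrocyclisation to the 2,2-dimethyl-2H-chromene; the other ortho carbon carries OH, so one regioisomer results.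

**Step 3**
Reactants: 5 8-hydroxy-2,2-dimethyl-2H-chromene-6-carbaldehyde
Product: 6 6-ethynyl-2,2-dimethyl-2H-chromen-8-ol
Conditions: Ohira–Bestmann reagent (1.3 equiv), K2CO3 (3 equiv), MeOH, 0 °C → rt
Reagents that add atoms: dimethyl (1-diazo-2-oxopropyl)phosphonate, CC(=O)C(=[N+]=[N-])P(=O)(OC)OC
Why: Ohira–Bestmann (Seyferth–Gilbert) homologation; the free OH is meta to the formyl group, so its phenoxide does not deactivate the aldehyde.

**Step 4**
Reactants: 7 2,4-dihydroxy-6-methoxybenzaldehyde (1.5 equiv); 6 6-ethynyl-2,2-dimethyl-2H-chromen-8-ol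
Product: 8 1-(2,4-dihydroxy-6-methoxyphenyl)-2-(8-hydroxy-2,2-dimethyl-2H-chromen-6-yl)prop-2-en-1-one
Conditions: [Rh(cod)Cl]2 (2.5 mol %), dppf (5 mol %), Na2CO3 (5 mol %), PhMe–1,4-dioxane (3:1), 60 °C; pH 5 buffer wash, rapid chromatography
Reagents that add atoms: none
Why: Salicylaldehyde-directed Rh(I) alkyne hydroacylation: the ortho-phenoxide chelates Rh, the aldehyde C–H adds oxidatively, and the acyl group is delivered to the internal, aryl-bearing alkyne carbon; the hydrogen-bonded 2'-hydroxy enone should not ring-close without a soluble base and is expected to be isolable.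

**Step 5**
Reactants: 8 1-(2,4-dihydroxy-6-methoxyphenyl)-2-(8-hydroxy-2,2-dimethyl-2H-chromen-6-yl)prop-2-en-1-one
Product: 10 (3S)-7-hydroxy-3-(8-hydroxy-2,2-dimethyl-2H-chromen-6-yl)-5-methoxy-2,3-dihydro-4H-chromen-4-one, via chromen-4-ol enol 9 (not isolated)
Conditions: TRIP (10 mol %, the enantiomer matched to 3S), CH2Cl2–PhMe (1:1), 0 °C → rt; filtration through neutral silica, no base at any point
Reagents that add atoms: none
Why: Proposed new method: chiral-phosphoric-acid-catalysed 6-endo-trig oxa-Michael addition/enantioselective protonation. The bifunctional acid hydrogen-bonds the ketone (P–OH) and the attacking 2'-OH (P=O); the phenol adds to the unsubstituted β-CH2 to form the O1–C2 bond and the achiral enol 9, which stays in the catalyst pocket and is protonated at C3 on one face through a P(=O)OH proton shuttle, setting 3S. The acid is too weak to re-enolise the product or protonate the chromene, so the stereocentre should not be scrambled. Closest known reaction types: CPA-catalysed conjugate addition/enantioselective protonation cascades of α-substituted enones (aza-Michael and Friedel–Crafts variants), CPA-catalysed protonation of enol derivatives of α-aryl ketones, and the racemic base-promoted oxa-Michael closure of 2'-hydroxy enones to chromanones.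

**Compound list**
1 | 3,4-dihydroxybenzaldehyde | O=Cc1ccc(O)c(O)c1 | starting material
2 | 3-chloro-3-methylbut-1-yne | C#CC(C)(C)Cl | starting material
3 | 3-hydroxy-4-[(2-methylbut-3-yn-2-yl)oxy]benzaldehyde | O=Cc1ccc(OC(C)(C)C#C)c(O)c1 | intermediate
4 | 3,4-dihydroxy-5-(3-methylbuta-1,2-dien-1-yl)benzaldehyde | O=Cc1cc(O)c(O)c(C=C=C(C)C)c1 | intermediate (not isolated)
5 | 8-hydroxy-2,2-dimethyl-2H-chromene-6-carbaldehyde | O=Cc1cc(O)c2c(c1)C=CC(C)(C)O2 | intermediate
6 | 6-ethynyl-2,2-dimethyl-2H-chromen-8-ol | C#Cc1cc(O)c2c(c1)C=CC(C)(C)O2 | intermediate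
7 | 2,4-dihydroxy-6-methoxybenzaldehyde | COc1cc(O)cc(O)c1C=O | starting material
8 | 1-(2,4-dihydroxy-6-methoxyphenyl)-2-(8-hydroxy-2,2-dimethyl-2H-chromen-6-yl)prop-2-en-1-one | COc1cc(O)cc(O)c1C(=O)C(=C)c1cc(O)c2c(c1)C=CC(C)(C)O2 | intermediate
9 | 3-(8-hydroxy-2,2-dimethyl-2H-chromen-6-yl)-5-methoxy-2H-chromene-4,7-diol | COc1cc(O)cc2c1C(O)=C(c1cc(O)c3c(c1)C=CC(C)(C)O3)CO2 | intermediate (not isolated)
10 | (3S)-7-hydroxy-3-(8-hydroxy-2,2-dimethyl-2H-chromen-6-yl)-5-methoxy-2,3-dihydro-4H-chromen-4-one | COc1cc(O)cc2c1C(=O)[C@@H](c1cc(O)c3c(c1)C=CC(C)(C)O3)CO2 | target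

**Totals**
Total steps: 5. Longest linear sequence: 5 (1 → 3 → 5 → 6 → 8 → 10).

**Three steps most likely to fail**

Step 5 (proposed new step). The risks are a slow cyclisation or low enantioselectivity. The fallback uses known chemistry, sets out from 8 and comes back at 10. Catalytic Et3N in MeOH at rt effects the ordinary base-promoted oxa-Michael closure to racemic 7-hydroxy-3-(8-hydroxy-2,2-dimethyl-2H-chromen-6-yl)-5-methoxychroman-4-one F1. Preparative chiral SFC (amylose carbamate phase, CO2/MeOH) separates 10 from (3R)-7-hydroxy-3-(8-hydroxy-2,2-dimethyl-2H-chromen-6-yl)-5-methoxychroman-4-one F2. F2 is returned to F1 by Et3N/MeOH enolisation and recycled.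

Step 4. The risks are the linear (E)-enone regioisomer, alkyne oligomerisation, and premature racemic ring closure. The fallback replaces hydroacylation by vinyl-anion addition and oxidation; it sets out from 6 and 7 and comes back at 8.
- 6 is silylated (TBSCl, imidazole, DMF) to tert-butyl[(6-ethynyl-2,2-dimethyl-2H-chromen-8-yl)oxy]dimethylsilane F3.
- Ni(dppp)Cl2-catalysed α-selective hydroalumination with DIBAL-H, then NBS, gives {[6-(1-bromoethenyl)-2,2-dimethyl-2H-chromen-8-yl]oxy}(tert-butyl)dimethylsilane F4.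
- 7 is bis-silylated to 2,4-bis[(tert-butyldimethylsilyl)oxy]-6-methoxybenzaldehyde F5.
- Br/Li exchange on F4 (t-BuLi, THF, −78 °C) and addition to F5, quenched cold, gives racemic 1-{2,4-bis[(tert-butyldimethylsilyl)oxy]-6-methoxyphenyl}-2-{8-[(tert-butyldimethylsilyl)oxy]-2,2-dimethyl-2H-chromen-6-yl}prop-2-en-1-ol F6.
- Dess–Martin oxidation (NaHCO3-buffered) gives 1-{2,4-bis[(tert-butyldimethylsilyl)oxy]-6-methoxyphenyl}-2-{8-[(tert-butyldimethylsilyl)oxy]-2,2-dimethyl-2H-chromen-6-yl}prop-2-en-1-one F7.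
- HF·pyridine (THF, 0 °C) removes the three silyl groups under non-basic conditions to give 8.

Step 1. The risks are 3-O- or bis-alkylation and sluggish reaction of the tertiary chloride. The fallback removes the regiochemical question by using a mono-phenol and unmasking later; it sets out from 2 and comes back at 5. Commercial 4-hydroxy-3-methoxybenzaldehyde (vanillin) F8 is alkylated with 2 (K2CO3, KI, CuI, DMF) to 3-methoxy-4-[(2-methylbut-3-yn-2-yl)oxy]benzaldehyde F9. Claisen/electrocyclisation (PhNEt2, 200 °C) gives 8-methoxy-2,2-dimethyl-2H-chromene-6-carbaldehyde F10. NaSEt in DMF at 110 °C cleaves the methyl ether by SN2 at methyl to give 5.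

**Further compounds**
F1 | step 5 | rac-7-hydroxy-3-(8-hydroxy-2,2-dimethyl-2H-chromen-6-yl)-5-methoxychroman-4-one | COc1cc(O)cc2c1C(=O)C(c1cc(O)c3c(c1)C=CC(C)(C)O3)CO2
F2 | step 5 | (3R)-7-hydroxy-3-(8-hydroxy-2,2-dimethyl-2H-chromen-6-yl)-5-methoxychroman-4-one | COc1cc(O)cc2c1C(=O)[C@H](c1cc(O)c3c(c1)C=CC(C)(C)O3)CO2
F3 | step 4 | tert-butyl[(6-ethynyl-2,2-dimethyl-2H-chromen-8-yl)oxy]dimethylsilane | C#Cc1cc(O[Si](C)(C)C(C)(C)C)c2c(c1)C=CC(C)(C)O2
F4 | step 4 | {[6-(1-bromoethenyl)-2,2-dimethyl-2H-chromen-8-yl]oxy}(tert-butyl)dimethylsilane | C=C(Br)c1cc(O[Si](C)(C)C(C)(C)C)c2c(c1)C=CC(C)(C)O2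
F5 | step 4 | 2,4-bis[(tert-butyldimethylsilyl)oxy]-6-methoxybenzaldehyde | COc1cc(O[Si](C)(C)C(C)(C)C)cc(O[Si](C)(C)C(C)(C)C)c1C=O
F6 | step 4 | rac-1-{2,4-bis[(tert-butyldimethylsilyl)oxy]-6-methoxyphenyl}-2-{8-[(tert-butyldimethylsilyl)oxy]-2,2-dimethyl-2H-chromen-6-yl}prop-2-en-1-ol | COc1cc(O[Si](C)(C)C(C)(C)C)cc(O[Si](C)(C)C(C)(C)C)c1C(O)C(=C)c1cc(O[Si](C)(C)C(C)(C)C)c2c(c1)C=CC(C)(C)O2
F7 | step 4 | 1-{2,4-bis[(tert-butyldimethylsilyl)oxy]-6-methoxyphenyl}-2-{8-[(tert-butyldimethylsilyl)oxy]-2,2-dimethyl-2H-chromen-6-yl}prop-2-en-1-one | COc1cc(O[Si](C)(C)C(C)(C)C)cc(O[Si](C)(C)C(C)(C)C)c1C(=O)C(=C)c1cc(O[Si](C)(C)C(C)(C)C)c2c(c1)C=CC(C)(C)O2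
F8 | step 1 | 4-hydroxy-3-methoxybenzaldehyde (vanillin, commercial input) | COc1cc(C=O)ccc1O
F9 | step 1 | 3-methoxy-4-[(2-methylbut-3-yn-2-yl)oxy]benzaldehyde | COc1cc(C=O)ccc1OC(C)(C)C#C
F10 | step 1 | 8-methoxy-2,2-dimethyl-2H-chromene-6-carbaldehyde | COc1cc(C=O)cc2C=CC(C)(C)Oc12
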